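**Plan**

- Numbering: ring C1 (side chain), C2 (tiglate), C3 (ketone), C4 (methyl), C5, C6; chain C7(=C12H2)–C8(=O)–C9=C10–C11(CH3)2OOH. β is the ring face that carries the C1 chain, α the opposite face.
- Enabling feature: C3 with its oxygen, C4 with its methyl, C5 and C6 are the four carbons of a 1-silyloxy-2-methylbutadiene; the trans C1/C2 pair is the E-alkene of a methyl enone whose acetyl group is a latent C2–O bond.
- Cuts, last to first: C11–OOH (singlet-oxygen ene), C10=C11 (cross-metathesis), C8–C9 (allylboration), C7=C12 (α-methylenation), tiglate C–O, epoxide and C2–O (peracid), then C2–C3 and C1–C6 of the carbocycle.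
- Forward: the cyclohexene is made first from two acyclic pieces by a catalytic enantioselective Diels–Alder reaction; the oxirane is fused on, the ester exchanged, C3 oxidised, and the chain grown from the C1 hydroxyethyl arm.
- Stereochemistry: C1, C2, C3 from the cycloaddition (E-enone gives trans C1/C2, endo gives cis C2/C3, catalyst gives the absolute sense); C2–O by Baeyer–Villiger migration with retention; C4/C5 by peracid attack anti to the C3 silyl ether; C3 later becomes the ketone.

Key step: step 5

Assumption: the (R)-diphenylprolinol-derived catalyst of step 5 is taken to follow the α-C–H···O binding model for acyclic enones (diene on the Cα-re face); if the sense proved opposite, the mirror-image catalyst from (S)-diphenylprolinol would be used with no other change.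

Remark: both hydroxyls are carried as TBS ethers so that one fluoride treatment (step 9) frees them together.

**Route**

Step 1
Reactants: 1 propane-1,3-diol
Product: 2 3-(tert-butyldimethylsilyloxy)propan-1-ol
Conditions: NaH (1.0 equiv), THF, 0 °C → rt; TBSCl (1.0 equiv), rt
Reagents that add atoms: tert-butyldimethylsilyl chloride, CC(C)(C)[Si](C)(C)Cl
Why: O-silylation of the sparingly soluble monosodium alkoxide of a symmetrical diol (Williamson-type monoprotection) should stop at the mono-ether.

Step 2
Reactants: 2 3-(tert-butyldimethylsilyloxy)propan-1-ol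
Product: 3 3-(tert-butyldimethylsilyloxy)propanal
Conditions: PhI(OAc)2 (1.1 equiv), TEMPO (10 mol%), CH2Cl2, rt
Reagents that add atoms: none
Why: TEMPO/oxoammonium oxidation of a primary alcohol stops at the aldehyde and is neutral enough to avoid β-elimination of the silyloxy group.

Step 3
Reactants: 3 3-(tert-butyldimethylsilyloxy)propanal; 4 1-(triphenylphosphoranylidene)propan-2-one
Product: 5 (E)-6-(tert-butyldimethylsilyloxy)hex-3-en-2-one
Conditions: CH2Cl2, rt
Reagents that add atoms: none
Why: Wittig olefination with a ketone-stabilised ylide should give the E-enone.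

Step 4
Reactants: 6 (E)-2-methylbut-2-enal
Product: 7 (1E)-1-(tert-butyldimethylsilyloxy)-2-methylbuta-1,3-diene
Conditions: TBSOTf (1.1 equiv), Et3N (1.5 equiv), Et2O, 0 °C → rt
Reagents that add atoms: tert-butyldimethylsilyl trifluoromethanesulfonate, CC(C)(C)[Si](C)(C)OS(=O)(=O)C(F)(F)F
Why: Silyl dienol ether formation (O-silylation of the enal, then γ-deprotonation of the C4 methyl group) should transfer the s-trans geometry of the enal into the 1E enol ether.

Step 5
Reactants: 5 (E)-6-(tert-butyldimethylsilyloxy)hex-3-en-2-one; 7 (1E)-1-(tert-butyldimethylsilyloxy)-2-methylbuta-1,3-diene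
Product: 8 endo cycloadduct (acetyl cis to C3–OTBS and trans to the C1 arm)
Conditions: (R)-diphenylprolinol-derived B-(o-tolyl)oxazaborolidine (20 mol%), Tf2NH (18 mol%), 7 (2 equiv), CH2Cl2, −78 → −40 °C
Reagents that add atoms: none
Why: The cationic oxazaborolidine binds the ketone oxygen of s-trans 5 and lowers its LUMO, and the diene adds in a concerted, asynchronous [4+2] cycloaddition in which the unsubstituted diene terminus (future C6, largest HOMO coefficient) bonds first to the β-carbon (C1) and the silyloxy-bearing terminus (C3) then bonds to the α-carbon (C2). The closest known reaction type is the oxazaborolidinium-catalysed enantioselective Diels–Alder reaction of 1-silyloxydienes with acyclic α,β-unsaturated ketones. The cyclohexene is the only ring formed and closes by intermolecular [4+2] cycloaddition, both σ-bonds being made suprafacially on diene and dienophile. The trans C1/C2 relationship comes from the E geometry of 5, the cis C2/C3 relationship from the endo placement of the acetyl group under the 1E diene, and the absolute configuration of all three centres from the catalyst, whose aryl group covers one face of the bound enone so that the diene adds to the Cα-re/Cβ-si face. The step needs ortho regiochemistry, endo topology and one enantioface: the strongly donating 1-silyloxy group outweighs the weaker, opposing bias of the 2-methyl group, Lewis acid complexation reinforces the endo preference, and the catalyst selects the face.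

Step 6
Reactants: 8 endo cycloadduct
Product: 10 epoxy acetate, via epoxy ketone 9 (not isolated)
Conditions: mCPBA (3.5 equiv), NaHCO3, CH2Cl2, 0 °C → rt
Reagents that add atoms: 3-chloroperbenzoic acid, O=C(OO)c1cccc(Cl)c1
Why: Prilezhaev epoxidation of the trisubstituted alkene should occur first on the β face, anti to the pseudoaxial C3 silyl ether (sets C4 and C5), and the same peracid then effects Baeyer–Villiger oxidation in which the secondary ring carbon C2 migrates in preference to methyl with retention (sets the C2–O bond).

Step 7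
Reactants: 10 epoxy acetate
Product: 11 epoxy alcohol
Conditions: DIBAL-H (2.5 equiv), CH2Cl2, −78 °C; aq. Rochelle salt
Reagents that add atoms: none
Why: Ester reduction by DIBAL-H frees the C2 hydroxyl at a temperature at which the aluminium alkoxide should neither open the oxirane nor allow 1,2-silyl migration from the cis C3 oxygen.

Step 8
Reactants: 11 epoxy alcohol; 12 tiglic acid
Product: 13 tiglate
Conditions: 12, 2,4,6-trichlorobenzoyl chloride, Et3N, toluene, rt; then 11, DMAP, rt → 40 °C
Reagents that add atoms: none
Why: Yamaguchi esterification (mixed anhydride, then acyl transfer through the N-acylpyridinium) acylates the equatorial C2 alcohol without breaking its C–O bond, so the configuration is kept.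

Step 9
Reactants: 13 tiglate
Product: 14 diol
Conditions: HF·pyridine, pyridine, THF, 0 °C → rt
Reagents that add atoms: none
Why: Fluoride-driven Si–O cleavage in a buffered, non-basic medium removes both silyl ethers without forming an alkoxide that could trigger tiglate migration or Payne rearrangement.

Step 10
Reactants: 14 diol
Product: 15 keto aldehyde
Conditions: Dess–Martin periodinane (3 equiv), NaHCO3, CH2Cl2, 0 °C → rt
Reagents that add atoms: none
Why: Dess–Martin oxidation converts the primary alcohol into the aldehyde and the C3 carbinol into the ketone in one neutral operation, leaving the epoxide and the C2 centre untouched.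

Step 11
Reactants: 15 keto aldehyde
Product: 16 α-methylene aldehyde
Conditions: 37% aq. CH2O, pyrrolidine (10 mol%), EtCO2H (10 mol%), i-PrOH, 45 °C
Reagents that add atoms: formaldehyde, C=O
Why: Amine-catalysed Mannich condensation (enamine of the aldehyde, addition to formaldehyde iminium, elimination of the amine) methylenates C7 selectively because the hindered ring ketone forms an enamine far more slowly.

Step 12
Reactants: 16 α-methylene aldehyde
Product: 17 allyl carbinol
Conditions: allylB(pin) (1.5 equiv), CH2Cl2, rt; aq. NaHCO3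
Reagents that add atoms: 2-allyl-4,4,5,5-tetramethyl-1,3,2-dioxaborolane, C=CCB1OC(C)(C)C(C)(C)O1
Why: Allylboration through a closed six-membered transition state is selective for the aldehyde over ketone and ester; the C8 carbinol forms as a mixture of epimers that is erased in step 14.

Step 13
Reactants: 17 allyl carbinol
Product: 18 prenyl carbinol
Conditions: Grubbs second-generation catalyst (5 mol%), 2-methylbut-2-ene/CH2Cl2, 35 °C
Reagents that add atoms: 2-methylbut-2-ene, CC=C(C)C
Why: Olefin cross-metathesis of the terminal alkene with excess 2-methylbut-2-ene is the standard allyl-to-prenyl conversion, and the 1,1-disubstituted and electron-poor trisubstituted alkenes should not engage the catalyst.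

Step 14
Reactants: 18 prenyl carbinol
Product: 19 skipped dienone
Conditions: Dess–Martin periodinane (1.5 equiv), NaHCO3, CH2Cl2, 0 °C
Reagents that add atoms: none
Why: Dess–Martin oxidation under buffered, base-free conditions should give the β,γ-unsaturated ketone without moving the C10=C11 double bond into conjugation.

Step 15
Reactants: 19 skipped dienone
Product: 20 CNP0284595.1
Conditions: O2, tetraphenylporphyrin (1 mol%), visible light, CH2Cl2, −20 °C
Reagents that add atoms: dioxygen, O=O
Why: In the Schenck ene reaction singlet oxygen attacks only the electron-rich C10=C11 alkene, bonds to the more substituted C11 and abstracts a C9 hydrogen activated by the adjacent carbonyl, so the double bond shifts into conjugation as the E-enone; no stereocentre is formed.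

**Compound list**

1 | propane-1,3-diol | OCCCO | starting material
2 | 3-(tert-butyldimethylsilyloxy)propan-1-ol | CC(C)(C)[Si](C)(C)OCCCO | intermediate
3 | 3-(tert-butyldimethylsilyloxy)propanal | CC(C)(C)[Si](C)(C)OCCC=O | intermediate
4 | 1-(triphenylphosphoranylidene)propan-2-one | CC(=O)C=P(c1ccccc1)(c1ccccc1)c1ccccc1 | starting material
5 | (E)-6-(tert-butyldimethylsilyloxy)hex-3-en-2-one | CC(=O)/C=C/CCO[Si](C)(C)C(C)(C)C | intermediate
6 | (E)-2-methylbut-2-enal (tiglaldehyde) | C/C=C(\C)C=O | starting material
7 | (1E)-1-(tert-butyldimethylsilyloxy)-2-methylbuta-1,3-diene | C=C/C(C)=C/O[Si](C)(C)C(C)(C)C | intermediate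
8 | endo cycloadduct, 1-[(1S,2S,6S)-2-(tert-butyldimethylsilyloxy)-6-[2-(tert-butyldimethylsilyloxy)ethyl]-3-methylcyclohex-3-en-1-yl]ethan-1-one (C2 acetyl α, C3 OTBS α, C1 arm β) | CC(C)(C)[Si](C)(C)OCC[C@@H]1CC=C(C)[C@@H](O[Si](C)(C)C(C)(C)C)[C@H]1C(C)=O | intermediate
9 | epoxy ketone: 8 with a β-4,5-epoxide (oxirane on the face of the C1 arm, anti to C3 OTBS) | CC(C)(C)[Si](C)(C)OCC[C@@H]1C[C@@H]2O[C@]2(C)[C@@H](O[Si](C)(C)C(C)(C)C)[C@H]1C(C)=O | intermediate
10 | epoxy acetate: C2 acetoxy α, C3 OTBS α, 4,5-epoxide β, C1 2-(TBSO)ethyl β | CC(C)(C)[Si](C)(C)OCC[C@@H]1C[C@@H]2O[C@]2(C)[C@@H](O[Si](C)(C)C(C)(C)C)[C@H]1OC(C)=O | intermediate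
11 | epoxy alcohol: as 10 with free C2 hydroxyl (α) | CC(C)(C)[Si](C)(C)OCC[C@@H]1C[C@@H]2O[C@]2(C)[C@@H](O[Si](C)(C)C(C)(C)C)[C@H]1O | intermediate
12 | tiglic acid, (E)-2-methylbut-2-enoic acid | C/C=C(\C)C(=O)O | starting material
13 | tiglate: as 11 with C2 (E)-2-methylbut-2-enoyloxy (α) | CC(C)(C)[Si](C)(C)OCC[C@@H]1C[C@@H]2O[C@]2(C)[C@@H](O[Si](C)(C)C(C)(C)C)[C@H]1OC(=O)/C(C)=C/C | intermediate
14 | diol: C3 hydroxyl (α) and C1 2-hydroxyethyl (β), C2 tiglate α, 4,5-epoxide β | OCC[C@@H]1C[C@@H]2O[C@]2(C)[C@@H](O)[C@H]1OC(=O)/C(C)=C/C | intermediate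
15 | keto aldehyde: C3 ketone, C1 2-oxoethyl (β), C2 tiglate α, 4,5-epoxide β | O=CC[C@@H]1C[C@@H]2O[C@]2(C)C(=O)[C@H]1OC(=O)/C(C)=C/C | intermediate
16 | α-methylene aldehyde: C1 bears 3-oxoprop-1-en-2-yl (C7=C12H2, C8 aldehyde) | C=C(C=O)[C@@H]1C[C@@H]2O[C@]2(C)C(=O)[C@H]1OC(=O)/C(C)=C/C | intermediate
17 | allyl carbinol: C1 bears 3-hydroxyhexa-1,5-dien-2-yl (C8 epimers) | C=CCC(O)C(=C)[C@@H]1C[C@@H]2O[C@]2(C)C(=O)[C@H]1OC(=O)/C(C)=C/C | intermediate
18 | prenyl carbinol: C1 bears 3-hydroxy-6-methylhepta-1,5-dien-2-yl (C8 epimers) | CC(C)=CCC(O)C(=C)[C@@H]1C[C@@H]2O[C@]2(C)C(=O)[C@H]1OC(=O)/C(C)=C/C | intermediate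
19 | skipped dienone: C1 bears 6-methyl-3-oxohepta-1,5-dien-2-yl | CC(C)=CCC(=O)C(=C)[C@@H]1C[C@@H]2O[C@]2(C)C(=O)[C@H]1OC(=O)/C(C)=C/C | intermediate
20 | CNP0284595.1, (1S,3S,4S,6S)-4-[(4E)-6-hydroperoxy-6-methyl-3-oxohepta-1,4-dien-2-yl]-1-methyl-2-oxo-7-oxabicyclo[4.1.0]heptan-3-yl (2E)-2-methylbut-2-enoate | C=C(C(=O)/C=C/C(C)(C)OO)[C@@H]1C[C@@H]2O[C@]2(C)C(=O)[C@H]1OC(=O)/C(C)=C/C | target

**Count**

Total: 15 steps. Longest linear sequence: 14 steps (1 → 2 → 3 → 5 → 8 → 10 → 11 → 13 → 14 → 15 → 16 → 17 → 18 → 19 → 20); the diene 7 is one step off the line.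

**Steps most likely to fail**

Step 5. The β-alkyl enone may be too weak a dienophile, so that protodesilylation of the diene or open-chain vinylogous Mukaiyama–Michael addition outruns ring closure, or the face discrimination erodes. The fallback raises the electrophile to the aldehyde oxidation level. It sets out from 3: Wittig reaction with (triphenylphosphoranylidene)acetaldehyde would give (E)-5-(tert-butyldimethylsilyloxy)pent-2-enal F1, a far stronger acceptor once bound to the same cationic oxazaborolidine (catalyst antipode chosen for the formyl C–H···O binding mode). Cycloaddition with 7 would give the endo aldehyde (1S,2S,6S)-2-(tert-butyldimethylsilyloxy)-6-[2-(tert-butyldimethylsilyloxy)ethyl]-3-methylcyclohex-3-ene-1-carbaldehyde F2. Addition of MeMgBr at −78 °C would give the methyl carbinol F3 (carbinol epimers), and Dess–Martin oxidation brings the material back to 8.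

Step 15. Hydrogen abstraction from the (Z)-methyl group of the prenyl unit may compete with abstraction at C9 and send the oxygen to C10, or the skipped enone may slip into conjugation before oxygenation. The fallback fixes the C11–O–O connectivity in a building block and joins it by metathesis. It sets out from 16: vinylmagnesium bromide at −90 °C (inverse addition, the unhindered enal reacting ahead of the doubly α-substituted ring ketone) would give the divinyl carbinol F4, and Dess–Martin oxidation the divinyl ketone F5. Separately, 2-methylbut-3-en-2-ol with 50% H2O2 and catalytic H2SO4 would give 2-methylbut-3-en-2-yl hydroperoxide F6, which 2-methoxypropene and PPTS convert into the peroxyketal 3-[(2-methoxypropan-2-yl)peroxy]-3-methylbut-1-ene F7. Cross-metathesis of F5 with F7 (Hoveyda–Grubbs second-generation catalyst, CH2Cl2, 40 °C) engages only the vinyl ketone and should give the E-configured peroxyketal of the target F8. AcOH/THF/H2O at rt then releases the hydroperoxide and the sequence comes back at 20.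

Step 6. Oxygen insertion into the hindered methyl ketone may be slow enough for 3-chlorobenzoic acid to open the new oxirane, or prolonged peracid exposure may erode material. The fallback reverses the order of the two oxidations. It sets out from 8: a Baeyer–Villiger oxidation with bis(trimethylsilyl) peroxide and a Lewis acid (SnCl4/trans-cyclohexane-1,2-diamine, CH2Cl2), a reagent pair that leaves alkenes alone, would give the cyclohexenyl acetate F9. Brief epoxidation of F9 with dimethyldioxirane in acetone at 0 °C, again anti to the C3 silyl ether, comes back to the route at 10.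

**Further compounds**

F1 | step 5 | (E)-5-(tert-butyldimethylsilyloxy)pent-2-enal | O=C/C=C/CCO[Si](C)(C)C(C)(C)C
F2 | step 5 | (1S,2S,6S)-2-(tert-butyldimethylsilyloxy)-6-[2-(tert-butyldimethylsilyloxy)ethyl]-3-methylcyclohex-3-ene-1-carbaldehyde | CC(C)(C)[Si](C)(C)OCC[C@@H]1CC=C(C)[C@@H](O[Si](C)(C)C(C)(C)C)[C@H]1C=O
F3 | step 5 | methyl carbinol, 1-[2-(tert-butyldimethylsilyloxy)-6-[2-(tert-butyldimethylsilyloxy)ethyl]-3-methylcyclohex-3-en-1-yl]ethan-1-ol with the ring configuration of 8 (carbinol epimers) | CC(C)(C)[Si](C)(C)OCC[C@@H]1CC=C(C)[C@@H](O[Si](C)(C)C(C)(C)C)[C@H]1C(C)O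
F4 | step 15 | divinyl carbinol: ring of 16 with C1 bearing 3-hydroxypenta-1,4-dien-2-yl (C8 epimers) | C=CC(O)C(=C)[C@@H]1C[C@@H]2O[C@]2(C)C(=O)[C@H]1OC(=O)/C(C)=C/C
F5 | step 15 | divinyl ketone: ring of 16 with C1 bearing 3-oxopenta-1,4-dien-2-yl | C=CC(=O)C(=C)[C@@H]1C[C@@H]2O[C@]2(C)C(=O)[C@H]1OC(=O)/C(C)=C/C
F6 | step 15 | 2-methylbut-3-en-2-yl hydroperoxide | C=CC(C)(C)OO
F7 | step 15 | 3-[(2-methoxypropan-2-yl)peroxy]-3-methylbut-1-ene | C=CC(C)(C)OOC(C)(C)OC
F8 | step 15 | 2-methoxypropan-2-yl peroxyketal of 20 | C=C(C(=O)/C=C/C(C)(C)OOC(C)(C)OC)[C@@H]1C[C@@H]2O[C@]2(C)C(=O)[C@H]1OC(=O)/C(C)=C/C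
F9 | step 6 | cyclohexenyl acetate, (1S,2R,6S)-2-(tert-butyldimethylsilyloxy)-6-[2-(tert-butyldimethylsilyloxy)ethyl]-3-methylcyclohex-3-en-1-yl acetate | CC(C)(C)[Si](C)(C)OCC[C@@H]1CC=C(C)[C@@H](O[Si](C)(C)C(C)(C)C)[C@H]1OC(C)=O
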